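**Retrosynthetic overview**

1. Side chain: butanal (1) and acetyl bromide (2) give racemic 1-bromobutyl acetate (3), which already holds C1' at the right oxidation level, its acetate and a radical-labile C–Br bond.
2. Ring: the only ring, furanone ring A (O1, C2, C3, C4, C5), is not formed in the route; it is bought whole as (5Z)-4-bromo-5-(bromomethylidene)furan-2(5H)-one (4), with C4–Br and the (Z)-C5=CHBr unit in place.
3. Enabling feature: the single ring hydrogen of 4, C3–H, lies between the C2 lactone carbonyl and C4–Br. A zinc amide removes it to give the C3-zinc reagent 5, which is stable because C3 and C4 share a five-membered ring, so bromide cannot be lost to a ring alkyne.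
4. Key disconnection: the C3–C1' bond of target 6, made by a nickel-catalysed enantioconvergent coupling of 5 with racemic 3. This one operation forms the bond, sets the only stereocentre (R) from both enantiomers of 3 and delivers the acetate.

Key step: step 2

Assumption: 4 is taken as a purchased compound (it is sold as a quorum-sensing inhibitor) and TMPZnCl·LiCl as its commercial THF solution; the (S,S) ligand is assumed to give the (R)-acetate and would be exchanged for its antipode if the sense of induction proved opposite.

**Step 1**
Reactants: 1 butanal; 2 acetyl bromide
Product: 3 rac-1-bromobutyl acetate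
Conditions: AcBr (1.05 equiv), ZnBr2 (0.5 mol %), CH2Cl2, −10 °C → 20 °C; volatiles removed, short-path distillation under reduced pressure, stored cold under argon
Reagents that add atoms: acetyl bromide (compound 2), CC(=O)Br
Why: The Lewis-acid-catalysed addition of an acyl bromide across an aldehyde carbonyl (1-haloalkyl ester formation through an O-acylated oxocarbenium bromide ion pair) is a long-known, fully atom-economic reaction, and the racemic stereocentre it creates is exactly what the stereoconvergent step 2 consumes.

**Step 2**
Reactants: 4 (5Z)-4-bromo-5-(bromomethylidene)furan-2(5H)-one; 3 rac-1-bromobutyl acetate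
Product: 6 (1R)-1-[(5Z)-4-bromo-5-(bromomethylidene)-2-oxo-2,5-dihydrofuran-3-yl]butyl acetate, via furanonylzinc chloride 5 (not isolated)
Conditions: 4, TMPZnCl·LiCl (1.1 equiv; TMP = 2,2,6,6-tetramethylpiperidin-1-yl), THF, 0 °C → 25 °C; then added slowly to 3 (1.5 equiv), NiBr2·DME (10 mol %; DME = 1,2-dimethoxyethane), (S,S)-Ph-BOX [2,2'-(propane-2,2-diyl)bis((4S)-4-phenyl-4,5-dihydrooxazole)] (12 mol %), THF/DMA, −20 °C
Reagents that add atoms: TMPZnCl·LiCl, CC1(C)CCCC(C)(C)N1[Zn]Cl.[Li+].[Cl-] (its ZnCl·LiCl stays in intermediate 5 only; no atom of it reaches 6)
Why: Proposed new method: TMPZnCl·LiCl, bound to the C2 carbonyl oxygen, removes the C3–H of ring A (a known directed zincation of unsaturated lactones) and gives alkenylzinc 5, which cannot expel its C4 bromide because that would place a triple bond in the five-membered ring. Ligated monovalent nickel abstracts bromine from either enantiomer of 3, the planar α-acetoxybutyl radical is captured by the alkenylnickel species formed from 5 by transmetalation, and the trivalent nickel intermediate reductively eliminates the C3–C1' bond, so both enantiomers of 3 converge on one product. The closest known reaction type is the nickel-catalysed enantioconvergent alkylation of racemic 1-bromoalkyl esters, together with enantioconvergent Negishi arylations and alkenylations of other activated racemic secondary alkyl halides; an alkenylzinc partner that itself carries two C(sp2)–Br bonds has not been shown. No ring is closed. The new stereocentre C1' is set under catalyst control, the acetate carbonyl oxygen chelating nickel in the alkylnickel intermediate so that the twofold-symmetric bis(oxazoline) distinguishes its two faces and the ligand enantiomer selects (R). The step needs activation of the C(sp3)–Br bond of 3 ahead of the two C(sp2)–Br bonds present in 4, 5 and 6, and this is secured by the α-acetoxy group, which makes that bond weak and its radical stabilised, and is supported by low temperature, an excess of 3 and slow addition of 5.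

**Compound list**

1 | butanal | CCCC=O | starting material
2 | acetyl bromide | CC(=O)Br | starting material
3 | rac-1-bromobutyl acetate | CCCC(Br)OC(C)=O | intermediate
4 | (5Z)-4-bromo-5-(bromomethylidene)furan-2(5H)-one | O=C1C=C(Br)/C(=C/Br)O1 | starting material
5 | [(5Z)-4-bromo-5-(bromomethylidene)-2-oxo-2,5-dihydrofuran-3-yl]zinc chloride, lithium chloride complex | Cl[Zn]C1=C(Br)/C(=C/Br)OC1=O.[Li+].[Cl-] | intermediate
6 | (1R)-1-[(5Z)-4-bromo-5-(bromomethylidene)-2-oxo-2,5-dihydrofuran-3-yl]butyl acetate | CCC[C@@H](OC(C)=O)C1=C(Br)/C(=C/Br)OC1=O | target

Total step count: 2
Longest linear sequence: 2 steps (1 → 3 → 6)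

**Steps most likely to fail** (the route has only two steps, so the ranking holds two entries)

1. Step 2 (bears the label "Proposed new method:").
   - What may go wrong: low-valent nickel may insert into the C4–Br or the exocyclic C–Br bond, so that the zinc reagent couples with itself. Uncatalysed racemic alkylation of 5 by 3, or weak facial discrimination at C1', may erode the enantiomeric purity. Zincation may also occur in part at the exocyclic =CHBr position.
   - Fallback (known chemistry, no nickel): it sets out from zinc reagent 5, made from 4 as in step 2, and comes back to the route at 6.
   - Zinc reagent 5 is treated with MgCl2 and butanal 1 in THF at 0 °C → 25 °C. This MgCl2-promoted 1,2-addition of an organozinc halide to an aldehyde should give racemic (5Z)-4-bromo-5-(bromomethylidene)-3-(1-hydroxybutyl)furan-2(5H)-one F1.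
   - Kinetic resolution of F1 with Burkholderia cepacia lipase and vinyl acetate in tert-butyl methyl ether at 30 °C should acetylate the (R)-alcohol, as the empirical size rule for lipase acylation of secondary alcohols predicts with ring A as the large group and propyl as the medium group. This should give 6 directly, beside unreacted (5Z)-4-bromo-5-(bromomethylidene)-3-[(1S)-1-hydroxybutyl]furan-2(5H)-one F2.
   - F2 is separated and converted into 6 by Mitsunobu inversion (AcOH, PPh3, DIAD, THF, 0 °C, betaine formed before the alcohol is added), so that both halves of F1 should end as 6.

2. Step 1.
   - What may go wrong: acid-promoted self-aldol condensation of butanal may compete with addition of the acyl bromide, and 3 may lose hydrogen bromide during distillation.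
   - Fallback: it sets out from 1 and comes back to the route at 3.
   - Butanal 1 is converted with Ac2O and KOAc at reflux into the enol ester but-1-en-1-yl acetate (E/Z mixture) F3, a standard enol acetate preparation.
   - Markovnikov addition of dry HBr to F3 in CH2Cl2 at −30 °C, the way 1-bromoalkyl esters are made from vinyl esters, should then give 3, which would be used without distillation.

**Further compounds**

F1 | step 2 | rac-(5Z)-4-bromo-5-(bromomethylidene)-3-(1-hydroxybutyl)furan-2(5H)-one | CCCC(O)C1=C(Br)/C(=C/Br)OC1=O
F2 | step 2 | (5Z)-4-bromo-5-(bromomethylidene)-3-[(1S)-1-hydroxybutyl]furan-2(5H)-one | CCC[C@H](O)C1=C(Br)/C(=C/Br)OC1=O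
F3 | step 1 | but-1-en-1-yl acetate (E/Z mixture) | CCC=COC(C)=O
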